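**Retrosynthetic overview**

1. Feature: ring B is a quinone in which C1 (OAr) and C2 (OMe) lie between the carbonyls C3 and C6, which is the oxygenation pattern of a squaric diester. C4 and C5 carry identical prenyl groups, so it does not matter which squarate carbonyl is attacked.
2. Ring B (as hydroquinone 19) comes from thermal ring expansion of the 4-alkenyl-4-hydroxycyclobutenone 16: 4π opening of the C3–C6 bond, then 6π closure forming C6–C5.
3. Carbinol 16 comes from aryl methyl squarate 7 and alkenyllithium 14 (C3–C4 bond). Squarate 7 comes from squaric ester chloride 6 (from dimethyl squarate 3) and the bis-MOM phenol 2 (ring A, from 1).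
4. Alkenyllithium 14 comes from (E)-vinyl iodide 13, made by hydrozirconation–iodination of the symmetrical alkyne 11, itself from acetylene 8 and two prenyl bromide 9.
5. Ring order: ring A and the four-membered ring are bought; ring B is the only ring made (step 8). The end game is MOM removal on the hydroquinone, then Ag2O oxidation to the quinone.

Key step: step 8

Remark: the alkenyllithium is taken to add mainly to the squarate carbonyl next to the OMe-bearing carbon (the carbonyl cross-conjugated with the weaker donor OAr). Addition at the other carbonyl would give a constitutional isomer that ring-expands to the same hydroquinone 19, so regiocontrol is not required.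

**Route**

Step 1
Reactants: 1 methyl 2,4,6-trihydroxybenzoate
Product: 2 methyl 2-hydroxy-4,6-bis(methoxymethoxy)benzoate
Conditions: MOMCl (2.1 equiv), i-Pr2NEt, CH2Cl2, 0 °C to rt
Reagents that add atoms: chloromethyl methyl ether (MOMCl), COCCl
Why: Williamson-type O-alkylation (MOM protection) should take the 4-hydroxyl and one 2-hydroxyl, while the last hydroxyl is held in a hydrogen bond to the ester carbonyl and should stay free with two equivalents of MOMCl.

Step 2
Reactants: 3 dimethyl squarate
Product: 5 3-hydroxy-4-methoxycyclobut-3-ene-1,2-dione (monomethyl squarate), via sodium salt 4 (not isolated)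
Conditions: NaOH (1.0 equiv), THF/H2O, 0 °C to rt; then aq HCl (1.0 equiv), evaporate, extract residue with acetone
Reagents that add atoms: sodium hydroxide, [Na+].[OH-]
Why: Vinylogous ester saponification by addition–elimination; after the first exchange the ring is an electron-rich semisquarate anion, so one equivalent of hydroxide should stop at the monoester.

Step 3
Reactants: 5 3-hydroxy-4-methoxycyclobut-3-ene-1,2-dione
Product: 6 3-chloro-4-methoxycyclobut-3-ene-1,2-dione
Conditions: (COCl)2 (1.2 equiv), DMF (cat.), CH2Cl2, 0 °C to rt
Reagents that add atoms: oxalyl chloride, O=C(Cl)C(=O)Cl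
Why: Conversion of a vinylogous carboxylic acid into its acid chloride through the chloroiminium (Vilsmeier-type) species from oxalyl chloride and DMF, a standard access to squaric ester chlorides.

Step 4
Reactants: 2 methyl 2-hydroxy-4,6-bis(methoxymethoxy)benzoate; 6 3-chloro-4-methoxycyclobut-3-ene-1,2-dione
Product: 7 methyl 2-[(2-methoxy-3,4-dioxocyclobut-1-en-1-yl)oxy]-4,6-bis(methoxymethoxy)benzoate
Conditions: i-Pr2NEt (1.2 equiv), CH2Cl2, −40 °C to 0 °C
Reagents that add atoms: none
Why: Addition–elimination at the chlorine-bearing carbon of the vinylogous acid chloride (O-acylation-type substitution); chloride leaves far more readily than methoxide, so the phenol should displace only chlorine and give the mixed aryl methyl squarate.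

Step 5
Reactants: 8 acetylene; 9 prenyl bromide (1-bromo-3-methylbut-2-ene)
Product: 11 2,9-dimethyldeca-2,7-dien-5-yne, via bis(bromomagnesio)acetylene 10 (not isolated)
Conditions: EtMgBr (2 equiv per acetylene), THF, rt to 50 °C; then CuCl (cat.), 9 (2 equiv), 0 °C to 45 °C
Reagents that add atoms: none
Why: Copper-catalysed allylic substitution of an alkynyl Grignard reagent, known for the bis-Grignard reagent of acetylene with allylic bromides; attack at the unhindered CH2 end of prenyl bromide (SN2, not SN2') should dominate because the alternative builds a quaternary carbon.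

Step 6
Reactants: 11 2,9-dimethyldeca-2,7-dien-5-yne
Product: 13 (5E)-5-iodo-2,9-dimethyldeca-2,5,8-triene, via alkenylzirconocene 12 (not isolated)
Conditions: Cp2Zr(H)Cl (1.1 equiv), THF, rt, dark; then I2 (1.05 equiv), 0 °C
Reagents that add atoms: iodine, II
Why: Hydrozirconation then iododezirconation; Cp2Zr(H)Cl adds Zr–H syn across the internal alkyne much faster than across trisubstituted prenyl alkenes, the symmetry of 11 removes any regiochemical question, and iodine replaces zirconium with retention to fix the (E) geometry.

Step 7
Reactants: 13 (5E)-5-iodo-2,9-dimethyldeca-2,5,8-triene; 7 methyl 2-[(2-methoxy-3,4-dioxocyclobut-1-en-1-yl)oxy]-4,6-bis(methoxymethoxy)benzoate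
Product: 16 methyl 2-({3-[(5E)-2,9-dimethyldeca-2,5,8-trien-5-yl]-3-hydroxy-2-methoxy-4-oxocyclobut-1-en-1-yl}oxy)-4,6-bis(methoxymethoxy)benzoate (racemic), via alkenyllithium 14 (not isolated), via lithium alkoxide 15 (not isolated)
Conditions: t-BuLi (2.0 equiv), Et2O, −78 °C; cannulate into 7 (1.0 equiv), THF, −78 °C; sat. aq NH4Cl at −78 °C
Reagents that add atoms: none
Why: Iodine–lithium exchange with retention of alkene geometry, then 1,2-addition of the hard alkenyllithium to a strained, highly electrophilic squarate carbonyl at −78 °C, which should outrun attack on the hindered 2,6-disubstituted benzoate or on the aryloxy-bearing ring carbon; the new carbinol centre forms as a racemate and is destroyed in step 8.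

Step 8
Reactants: 16 the 4-alkenyl-4-hydroxycyclobutenone
Product: 19 methyl 2-[2,5-dihydroxy-6-methoxy-3,4-bis(3-methylbut-2-en-1-yl)phenoxy]-4,6-bis(methoxymethoxy)benzoate, via dienylketene 17 (not isolated), via cyclohexadienone 18 (not isolated)
Conditions: toluene (degassed, ca. 0.02 M), 110 °C, argon
Reagents that add atoms: none
Why: Heating should open the C3–C6 bond of the cyclobutenone (ring B numbering) by conrotatory 4π electrocyclic ring opening to the (Z)-dienylketene 17, with the donor hydroxyl on C3 rotating outward and the alkenyl group inward, which is the torquoselectivity that brings the alkene terminus next to the ketene carbon. Thermal disrotatory 6π electrocyclisation then joins ketene carbon C6 to alkene terminus C5 and closes six-membered ring B as cyclohexadienone 18, which enolises by loss of the C5 hydrogen to hydroquinone 19. The closest known reaction is the Moore rearrangement of 4-alkenyl-4-hydroxycyclobutenones made from squarate esters. The only new sp3 centre (C5 of 18) is transient and is erased on aromatisation, so no stereocentre needs control. The (E) geometry set in step 6 puts hydrogen, not the prenyl CH2, on the inner face of the closing terminus, so closure should be unhindered, and the OAr and OMe groups on C1 and C2 are spectators. Dilute, degassed solution protects the electron-rich hydroquinone from oxidation and the ketene from intermolecular capture.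

Step 9
Reactants: 19 the bis-MOM hydroquinone
Product: 20 methyl 2-[2,5-dihydroxy-6-methoxy-3,4-bis(3-methylbut-2-en-1-yl)phenoxy]-4,6-dihydroxybenzoate
Conditions: conc. aq HCl (few equiv), MeOH (degassed), argon, rt to 40 °C
Reagents that add atoms: none
Why: Acid-catalysed acetal cleavage (transacetalisation to methanol) of the two aryl MOM ethers; it is done on the hydroquinone so that no electrophilic aryloxyquinone meets acidic methanol, and these conditions are known to spare C-prenyl groups next to phenols.

Step 10
Reactants: 20 the tetrahydroxy diaryl ether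
Product: 21 atrovirinone
Conditions: Ag2O (2 equiv), MgSO4, Et2O, rt
Reagents that add atoms: none
Why: Two-electron oxidation of a para-hydroquinone to the benzoquinone with Ag2O; the ester-deactivated resorcinol hydroxyls of ring A should not be oxidised under these neutral conditions.

**Compound list**

1 | methyl 2,4,6-trihydroxybenzoate | COC(=O)c1c(O)cc(O)cc1O | starting material
2 | methyl 2-hydroxy-4,6-bis(methoxymethoxy)benzoate | COC(=O)c1c(O)cc(OCOC)cc1OCOC | intermediate
3 | dimethyl squarate | COC1=C(OC)C(=O)C1=O | starting material
4 | sodium 2-methoxy-3,4-dioxocyclobut-1-en-1-olate | COC1=C([O-])C(=O)C1=O.[Na+] | intermediate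
5 | 3-hydroxy-4-methoxycyclobut-3-ene-1,2-dione | COC1=C(O)C(=O)C1=O | intermediate
6 | 3-chloro-4-methoxycyclobut-3-ene-1,2-dione | COC1=C(Cl)C(=O)C1=O | intermediate
7 | methyl 2-[(2-methoxy-3,4-dioxocyclobut-1-en-1-yl)oxy]-4,6-bis(methoxymethoxy)benzoate | COC(=O)c1c(OCOC)cc(OCOC)cc1OC1=C(OC)C(=O)C1=O | intermediate
8 | acetylene | C#C | starting material
9 | prenyl bromide | CC(C)=CCBr | starting material
10 | bis(bromomagnesio)acetylene | Br[Mg]C#C[Mg]Br | intermediate
11 | 2,9-dimethyldeca-2,7-dien-5-yne | CC(C)=CCC#CCC=C(C)C | intermediate
12 | chlorobis(cyclopentadienyl)[(5E)-2,9-dimethyldeca-2,5,8-trien-5-yl]zirconium | Cl[Zr](C1C=CC=C1)(C1C=CC=C1)/C(CC=C(C)C)=C/CC=C(C)C | intermediate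
13 | (5E)-5-iodo-2,9-dimethyldeca-2,5,8-triene | I/C(CC=C(C)C)=C/CC=C(C)C | intermediate
14 | [(5Z)-2,9-dimethyldeca-2,5,8-trien-5-yl]lithium (geometry of 13 retained) | [Li]/C(CC=C(C)C)=C/CC=C(C)C | intermediate
15 | lithium alkoxide of 16 (racemic) | COC(=O)c1c(OCOC)cc(OCOC)cc1OC1=C(OC)C([O-])(/C(CC=C(C)C)=C/CC=C(C)C)C1=O.[Li+] | intermediate
16 | methyl 2-({3-[(5E)-2,9-dimethyldeca-2,5,8-trien-5-yl]-3-hydroxy-2-methoxy-4-oxocyclobut-1-en-1-yl}oxy)-4,6-bis(methoxymethoxy)benzoate (racemic) | COC(=O)c1c(OCOC)cc(OCOC)cc1OC1=C(OC)C(O)(/C(CC=C(C)C)=C/CC=C(C)C)C1=O | intermediate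
17 | (Z)-dienylketene: aryloxy ketene carbon, then C(OMe)=C(OH), then the (E)-diprenyl alkene | COC(=O)c1c(OCOC)cc(OCOC)cc1OC(=C=O)/C(OC)=C(O)\C(CC=C(C)C)=C\CC=C(C)C | intermediate
18 | 2-aryloxy-4-hydroxy-3-methoxy-5,6-bis(3-methylbut-2-en-1-yl)cyclohexa-2,4-dien-1-one (racemic at C6; aryl is bis-MOM ring A) | COC(=O)c1c(OCOC)cc(OCOC)cc1OC1=C(OC)C(O)=C(CC=C(C)C)C(CC=C(C)C)C1=O | intermediate
19 | methyl 2-[2,5-dihydroxy-6-methoxy-3,4-bis(3-methylbut-2-en-1-yl)phenoxy]-4,6-bis(methoxymethoxy)benzoate | COC(=O)c1c(OCOC)cc(OCOC)cc1Oc1c(OC)c(O)c(CC=C(C)C)c(CC=C(C)C)c1O | intermediate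
20 | methyl 2-[2,5-dihydroxy-6-methoxy-3,4-bis(3-methylbut-2-en-1-yl)phenoxy]-4,6-dihydroxybenzoate | COC(=O)c1c(O)cc(O)cc1Oc1c(OC)c(O)c(CC=C(C)C)c(CC=C(C)C)c1O | intermediate
21 | atrovirinone, methyl 2,4-dihydroxy-6-{[2-methoxy-4,5-bis(3-methylbut-2-en-1-yl)-3,6-dioxocyclohexa-1,4-dien-1-yl]oxy}benzoate | COC(=O)c1c(O)cc(O)cc1OC1=C(OC)C(=O)C(CC=C(C)C)=C(CC=C(C)C)C1=O | target

**Step count**

Total steps: 10. Longest linear sequence: 7 steps (3 → 5 → 6 → 7 → 16 → 19 → 20 → 21).

**Three steps most likely to fail**

Step 7. The alkenyllithium may attack the aryloxy-bearing ring carbon (addition–elimination with loss of ring A as phenoxide) or the benzoate ester instead of adding 1,2 to a ring carbonyl. Proton transfer from the doubly allylic CH2 groups may also quench the reagent. The fallback avoids the iodide and the lithium reagent. It sets out from alkyne 11 and squarate 7. Hydrozirconation of 11 gives 12, which is transmetalated with Me2Zn (toluene/CH2Cl2, −60 °C to 0 °C) to the alkenyl(methyl)zinc reagent F1. This reagent is much less basic, tolerates esters, and is known to add to aldehydes and activated ketones. Addition to the activated carbonyl of 7 should give the methylzinc alkoxide F2, and NH4Cl work-up returns to the route at 16.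

Step 8. If some of the ring opening proceeds with inward rotation of the hydroxyl, the ketene is captured by that hydroxyl to give a butenolide. The free hydroquinone may also degrade at 110 °C. The fallback masks the hydroxyl before heating. It sets out from 16, which is silylated (TESOTf, 2,6-lutidine, CH2Cl2, −78 °C) to the triethylsilyl ether F3. A silyloxy group is also an outward-rotating donor and cannot add to the ketene. Thermolysis in toluene should pass through the silyloxy dienylketene F4 and the silyloxy cyclohexadienone F5 to the more robust mono-silylated hydroquinone F6. Methanolic HCl then removes the silyl group and both MOM ethers, returning to the route at 20.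

Step 9. During the time needed to cleave both MOM ethers, acid may cyclise a prenyl group onto the neighbouring hydroquinone hydroxyl (chroman formation) or add methanol across a prenyl alkene. The fallback reverses the order of the last two operations. It sets out from 19, which is oxidised first with Ag2O (Et2O, rt) to the bis-MOM quinone F7, where no hydroxyl flanks the prenyl groups. The MOM ethers are then hydrolysed with aqueous HCl in THF (rt to 40 °C), with no alcohol present, so that solvent cannot exchange the aryloxy or methoxy group on the quinone. This returns to the route at 21.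

**Further compounds**

F1 | step 7 | methyl[(5E)-2,9-dimethyldeca-2,5,8-trien-5-yl]zinc | C[Zn]/C(CC=C(C)C)=C/CC=C(C)C
F2 | step 7 | methylzinc alkoxide of 16 | COC(=O)c1c(OCOC)cc(OCOC)cc1OC1=C(OC)C(O[Zn]C)(/C(CC=C(C)C)=C/CC=C(C)C)C1=O
F3 | step 8 | triethylsilyl ether of 16 | COC(=O)c1c(OCOC)cc(OCOC)cc1OC1=C(OC)C(O[Si](CC)(CC)CC)(/C(CC=C(C)C)=C/CC=C(C)C)C1=O
F4 | step 8 | silyloxy dienylketene | COC(=O)c1c(OCOC)cc(OCOC)cc1OC(=C=O)/C(OC)=C(O[Si](CC)(CC)CC)\C(CC=C(C)C)=C\CC=C(C)C
F5 | step 8 | silyloxy cyclohexadienone (racemic) | COC(=O)c1c(OCOC)cc(OCOC)cc1OC1=C(OC)C(O[Si](CC)(CC)CC)=C(CC=C(C)C)C(CC=C(C)C)C1=O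
F6 | step 8 | mono-triethylsilyl ether of hydroquinone 19 (silyl on the oxygen next to the OMe-bearing carbon) | COC(=O)c1c(OCOC)cc(OCOC)cc1Oc1c(OC)c(O[Si](CC)(CC)CC)c(CC=C(C)C)c(CC=C(C)C)c1O
F7 | step 9 | bis-MOM ether of atrovirinone (quinone) | COC(=O)c1c(OCOC)cc(OCOC)cc1OC1=C(OC)C(=O)C(CC=C(C)C)=C(CC=C(C)C)C1=O
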